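C16–O acyl bond and C15 acid are traced back to a butenolide (C15/C16 lactone, a temporary ring that holds the 13Z geometry); C8=C17 to a C8 ketone; C9–C11 to a 1,6-Michael addition; the helper ester on C9 to an acetoacetate; C4–C5 and C9–C10 to one cation–olefin bicyclization; C6–C7 to a dianion alkylation.
Enabling feature: in ring B, C9 lies between quaternary C10 and the methylidene carbon C8; with C8 as a ketone and an allyl ester on C9, this hindered carbon is the only doubly activated, epimerizable position, and in 4-ethenylfuran-2(5H)-one the array C11=C12–C13=C14–C15(=O)–O–C16 offers C11 as an open δ-terminus.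
Forward: geranyl chloride + allyl acetoacetate; rings A and B close together; enzymatic resolution; C9–C11 union with the vinyl butenolide; Pd removal of the ester; methylenation; lactone opening and acylation.
Stereochemistry: trans C5/C10 from chair–chair folding of the E-alkene, absolute sense from a ketoreductase kinetic resolution; C9 from protonation and equilibration next to the C8 ketone (side chain equatorial); 13Z from the lactone ring; the acyl center from (R)-2-methylbutanoic acid.
Key step: step 5

Assumption: (R)-2-methylbutanoic acid and 4-bromofuran-2(5H)-one are bought, and a ketoreductase that reduces only the (4aS,8aS)-enantiomer of 4 is taken from a commercial screening panel.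

Step 1
Reactants: 1 allyl acetoacetate; 2 geranyl chloride
Product: 3 allyl (6E)-7,11-dimethyl-3-oxododeca-6,10-dienoate
Conditions: NaH (1.1 equiv), THF, 0 °C; n-BuLi (1.05 equiv), 0 °C; then 2, 0 → 23 °C; dilute aq. HCl
Reagents that add atoms: none
Why: Weiler dianion alkylation, in which the more basic terminal carbanion of the acetoacetate dianion displaces the primary allylic chloride in an SN2 reaction and leaves the E-alkene untouched.

Step 2
Reactants: 3 allyl (6E)-7,11-dimethyl-3-oxododeca-6,10-dienoate
Product: 4 rac-allyl (1S,4aR,8aR)-5,5,8a-trimethyl-2-oxodecahydronaphthalene-1-carboxylate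
Conditions: SnCl4 (2 equiv), CH2Cl2, 0 → 23 °C; aq. NaHCO3
Reagents that add atoms: none
Why: Lewis acid-mediated cation–olefin bicyclization terminated by the enol carbon of the chelated β-keto ester; chair–chair folding of the E-trisubstituted alkene should give the trans ring fusion (C5–H anti to the C10 methyl group), the ester settles equatorial at the enolizable C9, and the product is racemic.

Step 3
Reactants: 4 rac-allyl (1S,4aR,8aR)-5,5,8a-trimethyl-2-oxodecahydronaphthalene-1-carboxylate
Product: 5 allyl (1S,4aR,8aR)-5,5,8a-trimethyl-2-oxodecahydronaphthalene-1-carboxylate (the unreduced enantiomer)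
Conditions: ketoreductase, NADP+ (cat.), i-PrOH (co-substrate), KH2PO4/K2HPO4 buffer (pH 7), DMSO (10%), 30 °C, run to just past half conversion; chromatography
Reagents that add atoms: none
Why: Enzymatic kinetic resolution by enantioselective carbonyl reduction of a cyclic β-keto ester (the reaction type of yeast reductions of 2-oxocycloalkanecarboxylates): only the (4aS,8aS)-ketone should be reduced, so the (4aR,8aR)-ketone is recovered and no new stereocenter is formed in it.

Step 4
Reactants: 6 4-bromofuran-2(5H)-one; 7 tributyl(vinyl)stannane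
Product: 8 4-ethenylfuran-2(5H)-one
Conditions: Pd(PPh3)4 (3 mol%), BHT (trace), 1,4-dioxane, 90 °C
Reagents that add atoms: none
Why: Stille cross-coupling of the activated β-bromo enoate C–Br bond under zerovalent palladium catalysis; the neutral conditions spare the base-sensitive lactone.

Step 5
Reactants: 5 allyl (1S,4aR,8aR)-5,5,8a-trimethyl-2-oxodecahydronaphthalene-1-carboxylate; 8 4-ethenylfuran-2(5H)-one
Product: 9 allyl (1S,4aR,8aR)-5,5,8a-trimethyl-2-oxo-1-[2-(5-oxo-2,5-dihydrofuran-3-yl)ethyl]decahydronaphthalene-1-carboxylate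
Conditions: DBU (0.3 equiv), 8 (2 equiv, in portions), BHT (trace), MeCN, 23 → 45 °C
Reagents that add atoms: none
Why: DBU reversibly deprotonates C9 of 5, the only carbon flanked by both the C8 ketone and the allyl ester, and this enolate adds to the unsubstituted vinyl terminus (the future C11) of the dienyl lactone 8; proton transfer and base-mediated return of the double bond into the ring then give the conjugated butenolide, so all six side-chain carbons arrive in one bond-forming event. The closest known reaction types are the vinylogous (1,6) Michael addition of β-keto esters to 2,4-dienoates and the Michael addition of 2-alkoxycarbonyl decalones next to an angular methyl group to vinyl ketones. No ring is closed. The new quaternary stereocenter C9 is controlled by the axial C10 methyl group, which directs the acceptor to the opposite face of ring B; this configuration is of no consequence because C9 is reset in step 6. The step needs C- over O-alkylation, C9 over C7 and 1,6- over 1,4-addition: the soft, doubly stabilized enolate and the acidity of C9–H secure the first two, and the fully substituted C13 of 8 blocks the 1,4-mode. The lactone ring of 8 keeps C15 and C16 on the same side of C13=C14, which is the Z geometry of the target.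

Step 6
Reactants: 9 allyl (1S,4aR,8aR)-5,5,8a-trimethyl-2-oxo-1-[2-(5-oxo-2,5-dihydrofuran-3-yl)ethyl]decahydronaphthalene-1-carboxylate
Product: 10 4-{2-[(1S,4aR,8aR)-5,5,8a-trimethyl-2-oxodecahydronaphthalen-1-yl]ethyl}furan-2(5H)-one
Conditions: Pd(OAc)2 (5 mol%), PPh3 (15 mol%), HCO2H (2 equiv), Et3N (2.5 equiv), THF, 40 °C; then DBU (0.2 equiv), 23 °C
Reagents that add atoms: none
Why: Tsuji decarboxylation, in which zerovalent palladium ionizes the allyl ester, the β-keto carboxylate loses CO2 and formate reduces the allyl fragment to propene; the enol should be protonated on the face opposite the axial C10 methyl group, and the ketone-activated C9 equilibrates under DBU to the epimer with an equatorial side chain and axial hydrogen, which is the C9 configuration of the target.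

Step 7
Reactants: 10 4-{2-[(1S,4aR,8aR)-5,5,8a-trimethyl-2-oxodecahydronaphthalen-1-yl]ethyl}furan-2(5H)-one
Product: 11 4-{2-[(1R,4aR,8aR)-5,5,8a-trimethyl-2-methylidenedecahydronaphthalen-1-yl]ethyl}furan-2(5H)-one
Conditions: Zn, CH2Br2, TiCl4 (reagent preformed in THF), CH2Cl2, 0 → 23 °C
Reagents that add atoms: dibromomethane, BrCBr
Why: Takai–Lombardo methylenation, whose non-basic geminal dimetallic reagent should convert the hindered C8 ketone into the exocyclic alkene without epimerizing C9 and without attacking the lactone.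

Step 8
Reactants: 11 4-{2-[(1R,4aR,8aR)-5,5,8a-trimethyl-2-methylidenedecahydronaphthalen-1-yl]ethyl}furan-2(5H)-one; 12 (2R)-2-methylbutanoic acid
Product: 15 (2Z)-3-({[(2R)-2-methylbutanoyl]oxy}methyl)-5-[(1R,4aR,8aR)-5,5,8a-trimethyl-2-methylidenedecahydronaphthalen-1-yl]pent-2-enoic acid, via lithium hydroxy carboxylate 13 (not isolated), via acyl imidazole 14 (not isolated)
Conditions: LiOH·H2O (1.05 equiv), THF/H2O, 0 → 23 °C; evaporate, toluene azeotrope; NaH (1.1 equiv), DMF, −20 °C; 14 (1.3 equiv, from 12 and 1,1'-carbonyldiimidazole, THF, 23 °C), −20 → 0 °C; dilute aq. HCl to pH 3, 0 °C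
Reagents that add atoms: lithium hydroxide, [Li+].[OH-]
Why: Lactone saponification followed by alkoxide acylation with an N-acylimidazole: the alkoxide of the Z-hydroxy carboxylate should be acylated far faster than the carboxylate, so no mixed anhydride forms that could close the lactone again, the Z geometry is inherited from the ring, and unreacted 13 returns to 11 on acidification.

Compound list
1 | allyl acetoacetate | CC(=O)CC(=O)OCC=C | starting material
2 | geranyl chloride, (2E)-1-chloro-3,7-dimethylocta-2,6-diene | CC(C)=CCC/C(C)=C/CCl | starting material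
3 | allyl (6E)-7,11-dimethyl-3-oxododeca-6,10-dienoate | C=CCOC(=O)CC(=O)CC/C=C(\C)CCC=C(C)C | intermediate
4 | rac-allyl (1S,4aR,8aR)-5,5,8a-trimethyl-2-oxodecahydronaphthalene-1-carboxylate (racemate, trans-fused, ester equatorial) | O=C1CC[C@@H]2C(C)(C)CCC[C@@]2(C)[C@@H]1C(=O)OCC=C.O=C1CC[C@H]2C(C)(C)CCC[C@]2(C)[C@H]1C(=O)OCC=C | intermediate
5 | allyl (1S,4aR,8aR)-5,5,8a-trimethyl-2-oxodecahydronaphthalene-1-carboxylate | O=C1CC[C@@H]2C(C)(C)CCC[C@@]2(C)[C@@H]1C(=O)OCC=C | intermediate
6 | 4-bromofuran-2(5H)-one | O=C1C=C(Br)CO1 | starting material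
7 | tributyl(vinyl)stannane | C=C[Sn](CCCC)(CCCC)CCCC | starting material
8 | 4-ethenylfuran-2(5H)-one | C=CC1=CC(=O)OC1 | intermediate
9 | allyl (1S,4aR,8aR)-5,5,8a-trimethyl-2-oxo-1-[2-(5-oxo-2,5-dihydrofuran-3-yl)ethyl]decahydronaphthalene-1-carboxylate (side chain axial, anti to the 8a-methyl group) | O=C1CC[C@@H]2C(C)(C)CCC[C@@]2(C)[C@]1(CCC3=CC(=O)OC3)C(=O)OCC=C | intermediate
10 | 4-{2-[(1S,4aR,8aR)-5,5,8a-trimethyl-2-oxodecahydronaphthalen-1-yl]ethyl}furan-2(5H)-one | O=C1CC[C@@H]2C(C)(C)CCC[C@@]2(C)[C@@H]1CCC3=CC(=O)OC3 | intermediate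
11 | 4-{2-[(1R,4aR,8aR)-5,5,8a-trimethyl-2-methylidenedecahydronaphthalen-1-yl]ethyl}furan-2(5H)-one | C=C1CC[C@@H]2C(C)(C)CCC[C@@]2(C)[C@@H]1CCC3=CC(=O)OC3 | intermediate
12 | (2R)-2-methylbutanoic acid | CC[C@@H](C)C(=O)O | starting material
13 | lithium (2Z)-3-(hydroxymethyl)-5-[(1R,4aR,8aR)-5,5,8a-trimethyl-2-methylidenedecahydronaphthalen-1-yl]pent-2-enoate | C=C1CC[C@@H]2C(C)(C)CCC[C@@]2(C)[C@@H]1CC/C(=C/C(=O)[O-])CO.[Li+] | intermediate
14 | 1-[(2R)-2-methylbutanoyl]-1H-imidazole | CC[C@@H](C)C(=O)n1ccnc1 | intermediate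
15 | (2Z)-3-({[(2R)-2-methylbutanoyl]oxy}methyl)-5-[(1R,4aR,8aR)-5,5,8a-trimethyl-2-methylidenedecahydronaphthalen-1-yl]pent-2-enoic acid | C=C1CC[C@@H]2C(C)(C)CCC[C@@]2(C)[C@@H]1CC/C(=C/C(=O)O)COC(=O)[C@H](C)CC | target

Total step count: 8. Longest linear sequence: 7 steps (steps 1, 2, 3, 5, 6, 7, 8).

Steps most likely to fail

Step 5. The conjugate addition may stall or run backwards at the congested C9 (a quaternary center beside quaternary C10), or 8 may oligomerize under base. The fallback sets out from 5 and uses the more electrophilic 1-[(tert-butyldimethylsilyl)oxy]but-3-en-2-one as a 1,4-acceptor (DBU, MeCN), which should give allyl (1S,4aR,8aR)-1-{4-[(tert-butyldimethylsilyl)oxy]-3-oxobutyl}-5,5,8a-trimethyl-2-oxodecahydronaphthalene-1-carboxylate F1. Tsuji decarboxylation under the conditions of step 6 would give (1S,4aR,8aR)-1-{4-[(tert-butyldimethylsilyl)oxy]-3-oxobutyl}-5,5,8a-trimethyloctahydronaphthalen-2(1H)-one F2, and HF·pyridine would free (1S,4aR,8aR)-1-(4-hydroxy-3-oxobutyl)-5,5,8a-trimethyloctahydronaphthalen-2(1H)-one F3. (Triphenylphosphoranylidene)ketene, Ph3P=C=C=O, in toluene at 80 °C would acylate the hydroxyl group and close the butenolide by intramolecular Wittig reaction, which returns to the route at 10.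

Step 8. The lactone may close again through a mixed anhydride, alkoxide formation may be incomplete, or the acyl donor may epimerize. The fallback sets out from 11, opens it to 13 as in the route, and alkylates the carboxylate with allyl bromide (DMF, 0 °C) to allyl (2Z)-3-(hydroxymethyl)-5-[(1R,4aR,8aR)-5,5,8a-trimethyl-2-methylidenedecahydronaphthalen-1-yl]pent-2-enoate F4. This would be esterified at once with 12 (N,N'-diisopropylcarbodiimide, DMAP, CH2Cl2, 0 °C) to allyl (2Z)-3-({[(2R)-2-methylbutanoyl]oxy}methyl)-5-[(1R,4aR,8aR)-5,5,8a-trimethyl-2-methylidenedecahydronaphthalen-1-yl]pent-2-enoate F5. Pd(PPh3)4 with morpholine in THF would then remove the allyl group, which returns to the route at 15.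

Step 3. The enzyme may discriminate poorly between the enantiomers or fail to turn over the hindered ketone. The fallback sets out from 4 and condenses it with (R)-1-phenylethylamine (AcOH cat., toluene, removal of water). This should give two diastereomeric enamino esters: allyl (4aR,8aR)-5,5,8a-trimethyl-2-{[(1R)-1-phenylethyl]amino}-3,4,4a,5,6,7,8,8a-octahydronaphthalene-1-carboxylate F6 and allyl (4aS,8aS)-5,5,8a-trimethyl-2-{[(1R)-1-phenylethyl]amino}-3,4,4a,5,6,7,8,8a-octahydronaphthalene-1-carboxylate F7. F6 would be separated by crystallization or chromatography and hydrolyzed with aqueous oxalic acid in THF, which returns to the route at 5.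

Further compounds
F1 | step 5 | allyl (1S,4aR,8aR)-1-{4-[(tert-butyldimethylsilyl)oxy]-3-oxobutyl}-5,5,8a-trimethyl-2-oxodecahydronaphthalene-1-carboxylate | O=C1CC[C@@H]2C(C)(C)CCC[C@@]2(C)[C@]1(CCC(=O)CO[Si](C)(C)C(C)(C)C)C(=O)OCC=C
F2 | step 5 | (1S,4aR,8aR)-1-{4-[(tert-butyldimethylsilyl)oxy]-3-oxobutyl}-5,5,8a-trimethyloctahydronaphthalen-2(1H)-one | O=C1CC[C@@H]2C(C)(C)CCC[C@@]2(C)[C@@H]1CCC(=O)CO[Si](C)(C)C(C)(C)C
F3 | step 5 | (1S,4aR,8aR)-1-(4-hydroxy-3-oxobutyl)-5,5,8a-trimethyloctahydronaphthalen-2(1H)-one | O=C1CC[C@@H]2C(C)(C)CCC[C@@]2(C)[C@@H]1CCC(=O)CO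
F4 | step 8 | allyl (2Z)-3-(hydroxymethyl)-5-[(1R,4aR,8aR)-5,5,8a-trimethyl-2-methylidenedecahydronaphthalen-1-yl]pent-2-enoate | C=C1CC[C@@H]2C(C)(C)CCC[C@@]2(C)[C@@H]1CC/C(=C/C(=O)OCC=C)CO
F5 | step 8 | allyl (2Z)-3-({[(2R)-2-methylbutanoyl]oxy}methyl)-5-[(1R,4aR,8aR)-5,5,8a-trimethyl-2-methylidenedecahydronaphthalen-1-yl]pent-2-enoate | C=C1CC[C@@H]2C(C)(C)CCC[C@@]2(C)[C@@H]1CC/C(=C/C(=O)OCC=C)COC(=O)[C@H](C)CC
F6 | step 3 | allyl (4aR,8aR)-5,5,8a-trimethyl-2-{[(1R)-1-phenylethyl]amino}-3,4,4a,5,6,7,8,8a-octahydronaphthalene-1-carboxylate | N([C@H](C)c3ccccc3)C=1CC[C@@H]2C(C)(C)CCC[C@@]2(C)C=1C(=O)OCC=C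
F7 | step 3 | allyl (4aS,8aS)-5,5,8a-trimethyl-2-{[(1R)-1-phenylethyl]amino}-3,4,4a,5,6,7,8,8a-octahydronaphthalene-1-carboxylate | N([C@H](C)c3ccccc3)C=1CC[C@H]2C(C)(C)CCC[C@]2(C)C=1C(=O)OCC=C
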